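Your amber and ochre runs share their charges of starting material and reagent and differ in the free catalyst, 12 mM against 3.1 mM, so you can set their slopes against each other.

| setting | ochre | amber | flask |
|---|---|---|---|
| starting material | 1.5 M | 1.5 M | 1.5 M |
| reagent | 3 M | 3 M | 3.00 M |
| free catalyst | 3.1 mM | 12 mM | 6.2 mM |
| remark | run made earlier | run made earlier |  |

| ochre: time / min | ochre: product / % | amber: time / min | amber: product / % |
|---|---|---|---|
| 10.0 | 21.8 | 3.00 | 25.0 |
| 20.0 | 40.0 | 6.00 | 48.7 |
| 25.0 | 48.3 | 15.0 | 96.0 |
| 40.0 | 65.6 | 40.0 | 99.7 |

(each reading ± 0.3 percentage points)

- apparent order in reagent when 50% of the starting material are converted (percent change of the rate of making product for one percent more reagent charged)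
- apparent order in free catalyst when 50% of the starting material are converted (percent change of the rate of making product for one percent more free catalyst charged)

- what was read earlier has a scatter of 0.3 percentage points, one standard deviation
- no earlier run changes the charge of reagent; that part of a forecast is a guess

Take first order in free catalyst as the large part and reckon only the correction. The last slopes before half conversion, amber's from 3.00 min to 6.00 min and ochre's from 20.0 min to 25.0 min, give 0.153 above first order. Call this the excess order: the logarithm of the slope ratio over the logarithm of the charge ratio, less one. It is a reading, with the scatter of 0.3 percentage points behind it. So my number for the flask, charged with 6.2 mM, is 1.15.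

Your forecast says 1.12 (1 to 1.3), a little lower than mine, and 0.15 (−0.3 to 0.6) in reagent: “The reagent order is probably small, but it was never varied, so this is a guess with a wide range.”

The flask gives 1.2 in free catalyst and 0.054 in reagent.

    reagent + free catalyst → catalyst intermediate A (k = 2.30 M⁻¹ s⁻¹)
    catalyst intermediate A → catalyst intermediate B (k = 0.620 s⁻¹)
    catalyst intermediate B ⇌ by-product + catalyst intermediate C (K = 21.0 M, k = 0.520 s⁻¹)
    starting material + catalyst intermediate C → catalyst intermediate D (k = 2.10 M⁻¹ s⁻¹)
    catalyst intermediate D → free catalyst + product (k = 0.650 s⁻¹)
    2 free catalyst → spent catalyst A (k = 0.540 M⁻¹ s⁻¹)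
    by-product + catalyst intermediate B → spent catalyst B (k = 0.00190 M⁻¹ s⁻¹)

The flask's excess order is 0.200. In the same flask run without the turning of by-product + catalyst intermediate B into spent catalyst B, this deactivation, the apparent order in free catalyst is 1.0, so that step shifts the order by 0.201, the largest single effect on it. In the flask, spent catalyst B stands at 4.53% of the catalyst charged after 0.100 h and 56.1% after 0.500 h. The step also lowers the rate in the flask, as a part of what holds it down: without the step, the rate at half conversion is 1.20 times the actual one.

The earlier runs and the new flask come from a simulation on assumed constants; noise was put on by code.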